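**Plan**

- Feature used: each end ring is a 2,6,6-trimethylcyclohex-2-ene (carotenoid numbering: C1 = ring CMe2, C4=C5 = ring alkene, C6 = stereogenic ring methine, C7 = first chain carbon). Opened between C1 and C6 it is a geranyl-type 1,5-diene, so a tertiary cation at C1 can be trapped by a C5=C6 alkene, and loss of a C4 proton gives the ring alkene.
- Retrosynthesis: first both C11=C12 bonds (twofold Wittig, C15 + C10 + C15, so one chiral C15 salt serves both ends of the C2-symmetric target); then C9–C10 (vinyl addition) and C7=C8 (olefination) back to (R)-α-cyclocitral; last the ring bond C1–C6, by epoxide-initiated cationic cyclization of (R)-6,7-epoxygeranyl acetate.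
- The epoxide is a temporary helper: it supplies the C1 cation under a mild Lewis acid and a stereocenter (C2) that steers C6. Its oxygen is removed afterwards by radical deoxygenation.
- Forward: geranyl acetate → epoxide → ring closure → deoxygenation → C10 aldehyde → C13 enone → C15 phosphonium salt → twofold olefination of the C10 dialdehyde. Each ring arises once, at the C10 stage, and the chain is joined last.
- Stereochemistry: the catalyst-controlled Shi epoxidation sets C2, the chair-like cyclization relays it to C6 (6R), and 6R and 6'R both come from the same intermediate. C7=C8 is E from the olefination; the other chain alkenes reach all-E by thermal equilibration.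

Key step: step 2

Assumption: the C10 dialdehyde 11 (the usual central building block of carotenoid synthesis) and the D-fructose-derived Shi ketone are taken as purchasable.

**Route**

Step 1
Reactants: 1 geranyl acetate
Product: 2 (R)-6,7-epoxygeranyl acetate [(2E)-5-[(2R)-3,3-dimethyloxiran-2-yl]-3-methylpent-2-en-1-yl acetate]
Conditions: D-fructose-derived Shi ketone (30 mol %), KHSO5 (Oxone), K2CO3, Bu4NHSO4, MeCN/CH2(OMe)2/aq. Na2B4O7 buffer, 0 °C
Reagents that add atoms: potassium peroxymonosulfate, [K+].[O-]S(=O)(=O)OO
Why: Shi asymmetric epoxidation, in which the electrophilic chiral dioxirane should choose the electron-rich distal alkene over the alkene deactivated by the allylic acetate, and the spiro transition state of the D-fructose-derived ketone should deliver oxygen to the face that gives the (R)-epoxide.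

Step 2
Reactants: 2 (R)-6,7-epoxygeranyl acetate
Product: 3 [(1S,5R)-5-hydroxy-2,6,6-trimethylcyclohex-2-en-1-yl]methyl acetate (hydroxyl and CH2OAc cis)
Conditions: ZrCl4 (1.1 equiv), CH2Cl2, −78 °C to 0 °C; then H2O
Reagents that add atoms: none
Why: ZrCl4 binds the epoxide oxygen and polarizes the C1–O bond at the tertiary carbon; the C5=C6 alkene attacks C1 anti to the departing oxygen, and the tertiary C5 cation then loses the axial C4 proton, so a net isomerization gives the zirconium alkoxide of 3 with the C4=C5 ring alkene in place. The closest known reaction type is the Lewis-acid-promoted epoxy-olefin cyclization of 6,7-epoxygeranyl esters, the laboratory counterpart of the enzymatic closure of an open carotenoid end group. The six-membered ring closes in a 6-endo mode with respect to both the epoxide (C1 and C2 both end up in the ring) and the alkene (6-endo-trig), through a chair-like transition state. The new C6 stereocenter is controlled by the epoxide carbon C2: in the chair the C2–O bond and the CH2OAc group of the (E)-alkene both sit equatorial, which gives the cis (1S,5R) product, and because ionization and C–C bond formation are concerted the enantiomeric purity of 2 should be carried over. The step needs opening at the tertiary carbon (secured by cation stability), carbon rather than oxygen capture (the acetate is a poor nucleophile), and proton loss from C4 rather than from the C5 methyl or C6 (the C6–H is hindered and next to the electron-poor CH2OAc, and the zirconium chloro-alkoxide removes the axial ring proton).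

Step 3
Reactants: 3 [(1S,5R)-5-hydroxy-2,6,6-trimethylcyclohex-2-en-1-yl]methyl acetate
Product: 4 [(1S,5R)-5-[(1H-imidazol-1-ylcarbonothioyl)oxy]-2,6,6-trimethylcyclohex-2-en-1-yl]methyl acetate
Conditions: 1,1'-thiocarbonyldiimidazole, DMAP (cat.), ClCH2CH2Cl, 80 °C
Reagents that add atoms: 1,1'-thiocarbonyldiimidazole, S=C(n1ccnc1)n1ccnc1
Why: Thioacylation of the only free hydroxyl group (first half of a Barton–McCombie deoxygenation), which should proceed at the equatorial secondary alcohol on heating despite the neighbouring quaternary carbon.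

Step 4
Reactants: 4 [(1S,5R)-5-[(1H-imidazol-1-ylcarbonothioyl)oxy]-2,6,6-trimethylcyclohex-2-en-1-yl]methyl acetate
Product: 5 (R)-α-cyclogeranyl acetate [[(1R)-2,6,6-trimethylcyclohex-2-en-1-yl]methyl acetate]
Conditions: Bu3SnH, AIBN (cat.), toluene, 100 °C
Reagents that add atoms: none
Why: Barton–McCombie radical deoxygenation, in which the stannyl radical adds to C=S, β-scission gives the secondary ring radical, and this radical should take hydrogen from Bu3SnH faster than it rearranges, leaving C6 and the acetate untouched.

Step 5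
Reactants: 5 (R)-α-cyclogeranyl acetate
Product: 6 (R)-α-cyclogeraniol [[(1R)-2,6,6-trimethylcyclohex-2-en-1-yl]methanol]
Conditions: K2CO3 (cat.), MeOH, rt
Reagents that add atoms: none
Why: Base-catalysed transesterification of the acetate with methanol, mild enough to leave the non-acidic allylic C6–H and the ring alkene unchanged.

Step 6
Reactants: 6 (R)-α-cyclogeraniol
Product: 7 (R)-α-cyclocitral [(1R)-2,6,6-trimethylcyclohex-2-ene-1-carbaldehyde]
Conditions: Dess–Martin periodinane, NaHCO3, CH2Cl2, 0 °C to rt
Reagents that add atoms: none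
Why: Dess–Martin oxidation under buffered, non-basic conditions should give the α-stereogenic β,γ-unsaturated aldehyde without epimerization or migration of the alkene into conjugation, and the aldehyde is used directly.

Step 7
Reactants: 7 (R)-α-cyclocitral
Product: 8 (R)-α-ionone [(3E)-4-[(1R)-2,6,6-trimethylcyclohex-2-en-1-yl]but-3-en-2-one]
Conditions: (EtO)2P(O)CH2C(O)CH3, LiCl, iPr2NEt, MeCN, rt
Reagents that add atoms: diethyl (2-oxopropyl)phosphonate, CCOP(=O)(CC(C)=O)OCC
Why: Horner–Wadsworth–Emmons olefination under Masamune–Roush conditions (weak amine base, lithium chelation) should give the (E)-enone while sparing the epimerizable aldehyde.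

Step 8
Reactants: 8 (R)-α-ionone
Product: 9 vinyl-α-ionol [(1E)-3-methyl-1-[(1R)-2,6,6-trimethylcyclohex-2-en-1-yl]penta-1,4-dien-3-ol, both epimers at the carbinol carbon]
Conditions: CH2=CHMgBr, THF, −20 °C to 0 °C; then aq. NH4Cl
Reagents that add atoms: vinylmagnesium bromide, C=C[Mg]Br
Why: 1,2-addition of the Grignard reagent to the enone carbonyl (hard nucleophile, hindered β-position); the new carbinol center forms as a mixture, which does not matter because it is erased in step 9.

Step 9
Reactants: 9 vinyl-α-ionol
Product: 10 [(2E,4E)-3-methyl-5-[(1R)-2,6,6-trimethylcyclohex-2-en-1-yl]penta-2,4-dien-1-yl]triphenylphosphonium bromide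
Conditions: Ph3P·HBr, MeOH, rt
Reagents that add atoms: triphenylphosphine hydrobromide, [Br-].[PH+](c1ccccc1)(c1ccccc1)c1ccccc1
Why: Allylic transposition of SN1' type, in which HBr ionizes the tertiary doubly allylic alcohol to a pentadienyl cation that PPh3 captures at the unhindered primary terminus (the standard vinyl-ionol to C15 Wittig salt conversion), and the salt should crystallize mainly as the (2E,4E) isomer.

Step 10
Reactants: 10 C15 phosphonium bromide (2.2 equiv); 11 (2E,4E,6E)-2,7-dimethylocta-2,4,6-trienedial
Product: 14 (6R,6'R)-ε,ε-carotene, via C15 phosphorus ylide 12 (not isolated), via C25 apo-aldehyde 13 (not isolated)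
Conditions: NaOMe, MeOH/CH2Cl2, 0 °C to rt; then n-heptane, reflux
Reagents that add atoms: none
Why: Twofold Wittig olefination of the symmetrical dialdehyde by the semi-stabilized allylic ylide, in which any Z isomers at the new C11=C12 bonds (or at C9=C10) should equilibrate to the all-E polyene on heating, and two (R) units necessarily give the (6R,6'R) product.

**Compound list**

1 | geranyl acetate, (2E)-3,7-dimethylocta-2,6-dien-1-yl acetate | CC(C)=CCC/C(C)=C/COC(C)=O | starting material
2 | (R)-6,7-epoxygeranyl acetate, (2E)-5-[(2R)-3,3-dimethyloxiran-2-yl]-3-methylpent-2-en-1-yl acetate | CC1(C)O[C@@H]1CC/C(C)=C/COC(C)=O | intermediate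
3 | [(1S,5R)-5-hydroxy-2,6,6-trimethylcyclohex-2-en-1-yl]methyl acetate | CC1=CC[C@@H](O)C(C)(C)[C@H]1COC(C)=O | intermediate
4 | [(1S,5R)-5-[(1H-imidazol-1-ylcarbonothioyl)oxy]-2,6,6-trimethylcyclohex-2-en-1-yl]methyl acetate | CC1=CC[C@@H](OC(=S)n2ccnc2)C(C)(C)[C@H]1COC(C)=O | intermediate
5 | (R)-α-cyclogeranyl acetate, [(1R)-2,6,6-trimethylcyclohex-2-en-1-yl]methyl acetate | CC1=CCCC(C)(C)[C@H]1COC(C)=O | intermediate
6 | (R)-α-cyclogeraniol, [(1R)-2,6,6-trimethylcyclohex-2-en-1-yl]methanol | CC1=CCCC(C)(C)[C@H]1CO | intermediate
7 | (R)-α-cyclocitral, (1R)-2,6,6-trimethylcyclohex-2-ene-1-carbaldehyde | CC1=CCCC(C)(C)[C@H]1C=O | intermediate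
8 | (R)-α-ionone, (3E)-4-[(1R)-2,6,6-trimethylcyclohex-2-en-1-yl]but-3-en-2-one | CC1=CCCC(C)(C)[C@H]1/C=C/C(C)=O | intermediate
9 | vinyl-α-ionol, (1E)-3-methyl-1-[(1R)-2,6,6-trimethylcyclohex-2-en-1-yl]penta-1,4-dien-3-ol (carbinol epimers) | CC1=CCCC(C)(C)[C@H]1/C=C/C(C)(O)C=C | intermediate
10 | [(2E,4E)-3-methyl-5-[(1R)-2,6,6-trimethylcyclohex-2-en-1-yl]penta-2,4-dien-1-yl]triphenylphosphonium bromide | CC1=CCCC(C)(C)[C@H]1/C=C/C(C)=C/C[P+](c1ccccc1)(c1ccccc1)c1ccccc1.[Br-] | intermediate
11 | (2E,4E,6E)-2,7-dimethylocta-2,4,6-trienedial (C10 dialdehyde) | O=C/C(C)=C/C=C/C=C(C)/C=O | starting material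
12 | C15 phosphorus ylide, triphenyl[(2E,4E)-3-methyl-5-[(1R)-2,6,6-trimethylcyclohex-2-en-1-yl]penta-2,4-dien-1-ylidene]phosphorane | CC1=CCCC(C)(C)[C@H]1/C=C/C(C)=C/C=P(c1ccccc1)(c1ccccc1)c1ccccc1 | intermediate
13 | C25 apo-aldehyde, (2E,4E,6E,8E,10E,12E)-2,7,11-trimethyl-13-[(1R)-2,6,6-trimethylcyclohex-2-en-1-yl]trideca-2,4,6,8,10,12-hexaenal | CC1=CCCC(C)(C)[C@H]1/C=C/C(C)=C/C=C/C(C)=C/C=C/C=C(C)/C=O | intermediate
14 | (6R,6'R)-ε,ε-carotene | CC1=CCCC(C)(C)[C@H]1/C=C/C(C)=C/C=C/C(C)=C/C=C/C=C(C)/C=C/C=C(C)/C=C/[C@H]1C(C)=CCCC1(C)C | target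

**Step count and risks**

Total step count: 10. Longest linear sequence: 10 steps (1 to 14); compound 11 is bought.

Steps most likely to fail:

Step 2. Proton loss from the C5 cation may be unselective (exocyclic alkene, tetrasubstituted alkene with loss of the C6 stereocenter), or the cation may be diverted by acetate participation or by a hydride shift of the opened epoxide. Fallback from 2: the ring is closed by a radical instead of a cation. Cp2TiCl2 (cat.), Mn dust, Me3SiCl and 2,4,6-collidine in THF generate Cp2TiCl (trivalent titanium), which opens the epoxide homolytically; 6-endo radical cyclization and mixed disproportionation should give the exocyclic alkene [(1S,3R)-3-hydroxy-2,2-dimethyl-6-methylidenecyclohexyl]methyl acetate F1, with the same C1–C6 bond and the same configuration. A hydrogen-atom-transfer alkene isomerization (Co(salen)Cl, a trivalent cobalt complex, with catalytic PhSiH3) should then move the double bond into the ring on the less hindered C4 side, which rejoins the route at 3.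

Step 4. Thioacylation next to the quaternary carbon may be slow, the thiocarbonyl ester may eliminate thermally, or the homoallylic ring radical may rearrange before it is reduced. Fallback from 3: the oxygen is removed at the ketone level. Dess–Martin oxidation of 3 gives [(1S)-2,6,6-trimethyl-5-oxocyclohex-2-en-1-yl]methyl acetate F2. Condensation with p-toluenesulfonhydrazide gives [(1S)-2,6,6-trimethyl-5-[2-(4-methylbenzenesulfonyl)hydrazinylidene]cyclohex-2-en-1-yl]methyl acetate F3. Reduction with catecholborane followed by NaOAc (hydrazone reduction with loss of nitrogen and sulfinate) rejoins the route at 5.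

Step 9. Under the acidic conditions the ring alkene may migrate into conjugation, or the pentadienyl cation may lose the C6 proton, which would erode the enantiomeric purity. Fallback from 8: the C15 salt is built without a cation. Horner–Wadsworth–Emmons reaction of 8 with triethyl phosphonoacetate (NaH, THF) gives ethyl (2E,4E)-3-methyl-5-[(1R)-2,6,6-trimethylcyclohex-2-en-1-yl]penta-2,4-dienoate F4. Reduction with iBu2AlH gives (2E,4E)-3-methyl-5-[(1R)-2,6,6-trimethylcyclohex-2-en-1-yl]penta-2,4-dien-1-ol F5. Appel bromination (CBr4, PPh3) gives (2E,4E)-1-bromo-3-methyl-5-[(1R)-2,6,6-trimethylcyclohex-2-en-1-yl]penta-2,4-diene F6, and quaternization with PPh3 rejoins the route at 10.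

**Further compounds**

F1 | step 2 | [(1S,3R)-3-hydroxy-2,2-dimethyl-6-methylidenecyclohexyl]methyl acetate | C=C1CC[C@@H](O)C(C)(C)[C@H]1COC(C)=O
F2 | step 4 | [(1S)-2,6,6-trimethyl-5-oxocyclohex-2-en-1-yl]methyl acetate | CC1=CCC(=O)C(C)(C)[C@H]1COC(C)=O
F3 | step 4 | [(1S)-2,6,6-trimethyl-5-[2-(4-methylbenzenesulfonyl)hydrazinylidene]cyclohex-2-en-1-yl]methyl acetate | CC1=CCC(=NNS(=O)(=O)c2ccc(C)cc2)C(C)(C)[C@H]1COC(C)=O
F4 | step 9 | ethyl (2E,4E)-3-methyl-5-[(1R)-2,6,6-trimethylcyclohex-2-en-1-yl]penta-2,4-dienoate | CC1=CCCC(C)(C)[C@H]1/C=C/C(C)=C/C(=O)OCC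
F5 | step 9 | (2E,4E)-3-methyl-5-[(1R)-2,6,6-trimethylcyclohex-2-en-1-yl]penta-2,4-dien-1-ol | CC1=CCCC(C)(C)[C@H]1/C=C/C(C)=C/CO
F6 | step 9 | (2E,4E)-1-bromo-3-methyl-5-[(1R)-2,6,6-trimethylcyclohex-2-en-1-yl]penta-2,4-diene | CC1=CCCC(C)(C)[C@H]1/C=C/C(C)=C/CBr
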